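The route rests on cutting the heteroannular diene C9=C10–C1=C2, which runs through rings A and B on either side of quaternary C5 (eremophilane numbering), back to an ethynyl group (C10, C1) on C5 that sits between two alkene-ended arms. A single ruthenium-carbene cascade should then make the C9=C10 and C1=C2 bonds and close both six-membered rings, while every stereocentre of the bicycle is already present in the acyclic chain. The precursor is an acyclic dienyne: C5 bears methyl, ethynyl, a C6–C9 arm (C7 hydroxyl, C8 acetal ether, terminal vinyl) and a C4–C2 arm (C4 methyl, C3 silyl ether, isobutenyl end). Ketone, C7 side chain and both esters follow.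

Key step: step 11

Remark on numbering: eremophilane numbering is kept for every intermediate (ring B: C1–C5, C10; ring A: C5–C10; side chain C11–C13); β means the face of the C5 methyl group.

Remark on design: the alkyne comes in with the first starting material. The ring A arm carries a free C7 hydroxyl and a small methoxymethyl ether of defined configuration (8S, β). After ring closure C7 can therefore be oxidised at once, and the C8 oxygen, together with the C5 methyl, should steer the C7 addition.

Assumption: the (R,R)-bromoborane of step 3 is taken to be the antipode that leads to the (2S,3S) acid, i.e. the one that turns (E)-but-2-enyl propanoate into the (2S,3S) anti acid under the same conditions; should the first run show the opposite sense, the (S,S)-reagent is used with no other change.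

Step 1
Reactants: 1 (2E)-3-methylpent-2-en-4-yn-1-ol
Product: 3 (2E)-3-methyl-5-(trimethylsilyl)pent-2-en-4-yn-1-ol, via bis-silyl ether 2 (not isolated)
Conditions: n-BuLi (2.1 equiv), THF, −78 → 0 °C; Me3SiCl (2.2 equiv); then 1 M HCl, rt
Reagents that add atoms: chlorotrimethylsilane, C[Si](C)(C)Cl
Why: Double deprotonation gives the alkoxide–acetylide, both ends are silylated, and only the labile O–Si bond is hydrolysed on acidic work-up, which masks the alkyne C–H for the later hydroboration (C-silylation of a terminal alkyne).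

Step 2
Reactants: 3 (2E)-3-methyl-5-(trimethylsilyl)pent-2-en-4-yn-1-ol; 4 propanoyl chloride
Product: 5 (2E)-3-methyl-5-(trimethylsilyl)pent-2-en-4-yn-1-yl propanoate
Conditions: pyridine, CH2Cl2, 0 °C
Reagents that add atoms: none
Why: O-acylation of a primary allylic alcohol with an acid chloride should be clean (esterification).

Step 3
Reactants: 5 (2E)-3-methyl-5-(trimethylsilyl)pent-2-en-4-yn-1-yl propanoate
Product: 7 (2S,3S)-2,3-dimethyl-3-[(trimethylsilyl)ethynyl]pent-4-enoic acid, via boron ketene acetal 6 (not isolated)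
Conditions: (4R,5R)-2-bromo-1,3-bis{[3,5-bis(trifluoromethyl)phenyl]sulfonyl}-4,5-diphenyl-1,3,2-diazaborolidine (made from the bis-sulfonamide and BBr3), Et3N, toluene/hexane, −78 → −20 °C; aq. work-up
Reagents that add atoms: none
Why: The bromoborane and Et3N in a non-polar medium should give the E(O) boron ketene acetal (methyl trans to O–B), whose chair [3,3] shift onto the E alkene (C5 methyl axial, alkynyl equatorial) sets C4 and C5 in the like sense while the C2-symmetric sulfonamide ligand on boron selects the enolate face that leads to (2S,3S) (enantioselective Ireland–Claisen rearrangement).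

Step 4
Reactants: 7 (2S,3S)-2,3-dimethyl-3-[(trimethylsilyl)ethynyl]pent-4-enoic acid
Product: 8 (2S,3S)-2,3-dimethyl-3-[(trimethylsilyl)ethynyl]pent-4-en-1-ol
Conditions: LiAlH4, THF, 0 °C → rt; aq. potassium sodium tartrate (KNaC4H4O6)
Reagents that add atoms: none
Why: Hydride reduction of the acid to the primary alcohol leaves the alkene, the silyl alkyne and both stereocentres untouched, and the tartrate work-up avoids strong base (LiAlH4 reduction).

Step 5
Reactants: 8 (2S,3S)-2,3-dimethyl-3-[(trimethylsilyl)ethynyl]pent-4-en-1-ol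
Product: 9 (2S,3S)-2,3-dimethyl-3-[(trimethylsilyl)ethynyl]pent-4-enal
Conditions: Dess–Martin periodinane, NaHCO3, CH2Cl2, 0 °C → rt
Reagents that add atoms: none
Why: The base-free hypervalent-iodine oxidation stops at the aldehyde and should not epimerise the α-stereocentre C4 (Dess–Martin oxidation).

Step 6
Reactants: 9 (2S,3S)-2,3-dimethyl-3-[(trimethylsilyl)ethynyl]pent-4-enal; 10 2-methylprop-1-enylmagnesium bromide
Product: 11 (4S,5S,6S)-2,5,6-trimethyl-6-[(trimethylsilyl)ethynyl]octa-2,7-dien-4-ol
Conditions: THF, −78 → −40 °C; aq. NH4Cl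
Reagents that add atoms: none
Why: Felkin–Anh addition of the alkenyl Grignard reagent, anti to the bulky quaternary C5 substituent of the α-methyl aldehyde, should give the 3,4-syn alcohol with the (S) carbinol that becomes C3 (Grignard 1,2-addition).

Step 7
Reactants: 11 (4S,5S,6S)-2,5,6-trimethyl-6-[(trimethylsilyl)ethynyl]octa-2,7-dien-4-ol
Product: 12 (4S,5S,6S)-4-[(tert-butyldimethylsilyl)oxy]-2,5,6-trimethyl-6-[(trimethylsilyl)ethynyl]octa-2,7-diene
Conditions: t-BuMe2SiOTf, 2,6-lutidine, CH2Cl2, −78 → 0 °C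
Reagents that add atoms: tert-butyldimethylsilyl trifluoromethanesulfonate, CC(C)(C)[Si](C)(C)OS(=O)(=O)C(F)(F)F
Why: The silyl triflate is reactive enough for the hindered secondary allylic alcohol and the hindered base prevents ionisation of the allylic C–O bond (O-silylation).

Step 8
Reactants: 12 (4S,5S,6S)-4-[(tert-butyldimethylsilyl)oxy]-2,5,6-trimethyl-6-[(trimethylsilyl)ethynyl]octa-2,7-diene
Product: 15 (3S,4S,5S)-5-[(tert-butyldimethylsilyl)oxy]-3-ethynyl-3,4,7-trimethyloct-6-en-1-ol, via alkylborane 13 (not isolated), via silylalkyne alcohol 14 (not isolated)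
Conditions: 9-BBN, THF, 0 °C → rt; then NaOH, H2O2, H2O/MeOH, 0 °C → rt
Reagents that add atoms: hydrogen peroxide, OO
Why: 9-BBN adds with anti-Markovnikov regiochemistry to the only monosubstituted alkene, far faster than to the trisubstituted alkene or the silylated alkyne, and the alkaline methanolic peroxide work-up both oxidises the C–B bond and cleaves the alkynyl C–Si bond (hydroboration–oxidation with protodesilylation).

Step 9
Reactants: 15 (3S,4S,5S)-5-[(tert-butyldimethylsilyl)oxy]-3-ethynyl-3,4,7-trimethyloct-6-en-1-ol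
Product: 16 (3S,4S,5S)-5-[(tert-butyldimethylsilyl)oxy]-3-ethynyl-3,4,7-trimethyloct-6-enal
Conditions: Dess–Martin periodinane, NaHCO3, CH2Cl2, 0 °C → rt
Reagents that add atoms: none
Why: The primary alcohol is oxidised to the C7 aldehyde, which has no α-stereocentre, and the terminal alkyne and the allylic silyl ether tolerate the buffered reagent (Dess–Martin oxidation).

Step 10
Reactants: 16 (3S,4S,5S)-5-[(tert-butyldimethylsilyl)oxy]-3-ethynyl-3,4,7-trimethyloct-6-enal; 17 allyl methoxymethyl ether
Product: 19 (3S,4S,6S,7S,8S)-8-[(tert-butyldimethylsilyl)oxy]-6-ethynyl-3-(methoxymethoxy)-6,7,10-trimethylundeca-1,9-dien-4-ol, via allylborane 18 (not isolated)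
Conditions: 17, s-BuLi, THF, −78 °C; (+)-B-methoxydiisopinocampheylborane [(+)-Ipc2BOMe]; BF3·OEt2; then 16, −78 °C; NaOH, H2O2, 0 °C → rt
Reagents that add atoms: none
Why: The (Z)-γ-alkoxyallylborane reacts through a closed chair transition state to give the syn 1,2-diol monoether, and the isopinocampheyl groups of the reagent derived from (+)-Ipc2BOMe direct attack to the Re face of the unbranched aldehyde, which fixes C7 and C8 as (S,S) (asymmetric γ-alkoxyallylboration).

Step 11
Reactants: 19 (3S,4S,6S,7S,8S)-8-[(tert-butyldimethylsilyl)oxy]-6-ethynyl-3-(methoxymethoxy)-6,7,10-trimethylundeca-1,9-dien-4-ol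
Product: 20 (3S,4S,5S,7S,8S)-3α-[(tert-butyldimethylsilyl)oxy]-8β-(methoxymethoxy)-11,12,13-trinoreremophila-1,9-dien-7α-ol
Conditions: RuCl2(=CHPh)(PCy3)(1,3-dimesitylimidazolidin-2-ylidene) (second-generation Grubbs catalyst, 10 mol %), toluene (2 mM), 80 °C
Reagents that add atoms: none
Why: The benzylidene exchanges onto the monosubstituted C9 alkene, and the C9 alkylidene adds across the C10≡C1 triple bond through a ruthenacyclobutene that opens to the C9=C10 alkene and a C1 vinylcarbene. This carbene then undergoes ring-closing metathesis with the C2 isobutenyl alkene, giving C1=C2 and Ru=CMe2, which reloads on the next C9 vinyl group with loss of 2-methylpropene. The closest known reaction type is the tandem ring-closing dienyne metathesis that gives fused bicyclic 1,3-dienes. Ring A closes by exo-mode ene–yne ring closure (six-membered, C9 joining the proximal alkyne carbon C10) and ring B by six-membered alkene–carbene ring closure at C1/C2. No stereocentre is formed, and C3, C4, C5, C7 and C8 are not touched. The step needs the carbene to start at C9 and not at C2 (which would give a five/seven ring pair): this is secured by the unhindered monosubstituted C9 alkene next to a small acetal ether against a trisubstituted isobutenyl group and a neopentyl alkyne, and entry of a methylidene at the alkyne would still lead to the same diene.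

Step 12
Reactants: 20 (3S,4S,5S,7S,8S)-3α-[(tert-butyldimethylsilyl)oxy]-8β-(methoxymethoxy)-11,12,13-trinoreremophila-1,9-dien-7α-ol
Product: 21 (3S,4S,5S,8S)-3α-[(tert-butyldimethylsilyl)oxy]-8β-(methoxymethoxy)-11,12,13-trinoreremophila-1,9-dien-7-one
Conditions: Dess–Martin periodinane, NaHCO3, CH2Cl2, 0 °C; used at once
Reagents that add atoms: none
Why: Buffered, base-free oxidation of the secondary C7 alcohol should give the β,γ-unsaturated α-alkoxy ketone without moving the diene into conjugation, and the ketone is taken on without storage (Dess–Martin oxidation).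

Step 13
Reactants: 21 (3S,4S,5S,8S)-3α-[(tert-butyldimethylsilyl)oxy]-8β-(methoxymethoxy)-11,12,13-trinoreremophila-1,9-dien-7-one; 22 2-bromoprop-2-en-1-ol
Product: 24 (3S,4S,5S,7S,8S)-3α-[(tert-butyldimethylsilyl)oxy]-8β-(methoxymethoxy)eremophila-1,9,11(13)-triene-7β,12-diol, via dilithio reagent 23 (not isolated)
Conditions: 22, t-BuLi (3 equiv), Et2O, −78 → 0 °C; CeCl3, THF, −78 °C; then 21, −78 °C; aq. NH4Cl
Reagents that add atoms: none
Why: Bromine–lithium exchange gives the 2-lithioallyl alkoxide, whose cerium reagent adds to easily enolised ketones in preference to deprotonating them, and it should enter on the α face, away from the axial C5 methyl and anti to the β C8 oxygen, so that C7 receives a β hydroxyl and an α side chain (organocerium 1,2-addition).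

Step 14
Reactants: 24 (3S,4S,5S,7S,8S)-3α-[(tert-butyldimethylsilyl)oxy]-8β-(methoxymethoxy)eremophila-1,9,11(13)-triene-7β,12-diol
Product: 25 (3S,4S,5S,7S,8S)-12-acetoxy-3α-[(tert-butyldimethylsilyl)oxy]-8β-(methoxymethoxy)eremophila-1,9,11(13)-trien-7β-ol
Conditions: Ac2O, pyridine, CH2Cl2, 0 °C
Reagents that add atoms: acetic anhydride, CC(=O)OC(C)=O
Why: The primary allylic hydroxyl is acetylated much faster than the tertiary C7 hydroxyl in pyridine without DMAP (selective O-acetylation).

Step 15
Reactants: 25 (3S,4S,5S,7S,8S)-12-acetoxy-3α-[(tert-butyldimethylsilyl)oxy]-8β-(methoxymethoxy)eremophila-1,9,11(13)-trien-7β-ol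
Product: 26 (3S,4S,5S,7S,8S)-12-acetoxy-3α-[(tert-butyldimethylsilyl)oxy]eremophila-1,9,11(13)-triene-7β,8β-diol
Conditions: MgBr2·OEt2, n-BuSH, Et2O, rt
Reagents that add atoms: none
Why: Magnesium bromide activates the acetal and the thiol takes up the CH2OMe unit as the O,S-acetal, a near-neutral cleavage that should neither ionise the dienylic C8–O bond nor close a formal onto the neighbouring C7 hydroxyl, and it spares the silyl ether and the acetate (Lewis acid/thiol cleavage of a methoxymethyl ether).

Step 16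
Reactants: 26 (3S,4S,5S,7S,8S)-12-acetoxy-3α-[(tert-butyldimethylsilyl)oxy]eremophila-1,9,11(13)-triene-7β,8β-diol
Product: 27 (3S,4S,5S,7S)-12-acetoxy-3α-[(tert-butyldimethylsilyl)oxy]-7β-hydroxyeremophila-1,9,11(13)-trien-8-one
Conditions: Dess–Martin periodinane, NaHCO3, CH2Cl2, 0 °C → rt
Reagents that add atoms: none
Why: Only the secondary dienylic C8 alcohol can be oxidised, which gives the conjugated dienone and removes the temporary C8 stereocentre, while the tertiary C7 hydroxyl is inert (Dess–Martin oxidation).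

Step 17
Reactants: 27 (3S,4S,5S,7S)-12-acetoxy-3α-[(tert-butyldimethylsilyl)oxy]-7β-hydroxyeremophila-1,9,11(13)-trien-8-one
Product: 28 (3S,4S,5S,7S)-12-acetoxy-3α,7β-dihydroxyeremophila-1,9,11(13)-trien-8-one
Conditions: HF·pyridine, pyridine, THF, 0 °C → rt
Reagents that add atoms: none
Why: Buffered HF·pyridine cleaves the remaining secondary silyl ether without touching the acetate or the α-ketol (fluoride desilylation).

Step 18
Reactants: 29 (2R)-2-methylbutanoic acid
Product: 30 (2R)-2-methylbutan-1-ol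
Conditions: LiAlH4, Et2O, 0 °C → rt; aq. potassium sodium tartrate (KNaC4H4O6)
Reagents that add atoms: none
Why: Hydride reduction of the acid does not involve the stereocentre (LiAlH4 reduction).

Step 19
Reactants: 30 (2R)-2-methylbutan-1-ol; 31 2-(triphenylphosphoranylidene)propanal
Product: 33 (2E,4R)-2,4-dimethylhex-2-enal, via (2R)-2-methylbutanal 32 (not isolated)
Conditions: TEMPO (10 mol %), PhI(OAc)2, CH2Cl2, rt; then 31, 40 °C
Reagents that add atoms: none
Why: The base-free nitroxyl oxidation preserves the α-stereocentre of the volatile aldehyde, which is trapped in the same flask by the stabilised ylide to give the E enal (oxidation followed by Wittig olefination).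

Step 20
Reactants: 33 (2E,4R)-2,4-dimethylhex-2-enal; 34 triethyl phosphonoacetate
Product: 35 ethyl (2E,4E,6R)-4,6-dimethylocta-2,4-dienoate
Conditions: NaH, THF, 0 °C → rt
Reagents that add atoms: none
Why: The stabilised phosphonate anion adds to the enal faster than it deprotonates the γ position and gives the 2E alkene (Horner–Wadsworth–Emmons olefination).

Step 21
Reactants: 35 ethyl (2E,4E,6R)-4,6-dimethylocta-2,4-dienoate
Product: 36 (2E,4E,6R)-4,6-dimethylocta-2,4-dienoic acid
Conditions: LiOH, THF/MeOH/H2O, rt; then 1 M HCl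
Reagents that add atoms: lithium hydroxide, [Li+].[OH-]
Why: Hydroxide cleaves the ethyl ester without disturbing the diene geometry or the remote C6 stereocentre (saponification).

Step 22
Reactants: 28 (3S,4S,5S,7S)-12-acetoxy-3α,7β-dihydroxyeremophila-1,9,11(13)-trien-8-one; 36 (2E,4E,6R)-4,6-dimethylocta-2,4-dienoic acid
Product: 38 CNP0160850.1, 12-acetoxy-7β-hydroxy-8-oxoeremophila-1,9,11(13)-trien-3α-yl (2E,4E,6R)-4,6-dimethylocta-2,4-dienoate, via mixed anhydride 37 (not isolated)
Conditions: 2,4,6-trichlorobenzoyl chloride, Et3N, THF, rt; then 28, DMAP, toluene, rt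
Reagents that add atoms: none
Why: The mixed anhydride acylates the secondary allylic C3 hydroxyl under DMAP catalysis while the tertiary C7 hydroxyl stays free, and the mild base should leave the dienoate geometry intact (Yamaguchi esterification).

Compound list
1 | (2E)-3-methylpent-2-en-4-yn-1-ol | C#C/C(C)=C/CO | starting material
2 | trimethyl{[(2E)-3-methyl-5-(trimethylsilyl)pent-2-en-4-yn-1-yl]oxy}silane | C[Si](C)(C)C#C/C(C)=C/CO[Si](C)(C)C | intermediate
3 | (2E)-3-methyl-5-(trimethylsilyl)pent-2-en-4-yn-1-ol | C[Si](C)(C)C#C/C(C)=C/CO | intermediate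
4 | propanoyl chloride | CCC(=O)Cl | starting material
5 | (2E)-3-methyl-5-(trimethylsilyl)pent-2-en-4-yn-1-yl propanoate | CCC(=O)OC/C=C(\C)C#C[Si](C)(C)C | intermediate
6 | E(O) boron ketene acetal of 5 carrying the (4R,5R)-1,3-bis(arylsulfonyl)-4,5-diphenyl-1,3,2-diazaborolidin-2-yl group on oxygen | C/C=C(/OB1N(S(=O)(=O)c2cc(C(F)(F)F)cc(C(F)(F)F)c2)[C@H](c2ccccc2)[C@@H](c2ccccc2)N1S(=O)(=O)c1cc(C(F)(F)F)cc(C(F)(F)F)c1)OC/C=C(\C)C#C[Si](C)(C)C | intermediate
7 | (2S,3S)-2,3-dimethyl-3-[(trimethylsilyl)ethynyl]pent-4-enoic acid | C=C[C@](C)(C#C[Si](C)(C)C)[C@H](C)C(=O)O | intermediate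
8 | (2S,3S)-2,3-dimethyl-3-[(trimethylsilyl)ethynyl]pent-4-en-1-ol | C=C[C@](C)(C#C[Si](C)(C)C)[C@H](C)CO | intermediate
9 | (2S,3S)-2,3-dimethyl-3-[(trimethylsilyl)ethynyl]pent-4-enal | C=C[C@](C)(C#C[Si](C)(C)C)[C@H](C)C=O | intermediate
10 | 2-methylprop-1-enylmagnesium bromide | CC(C)=C[Mg]Br | starting material
11 | (4S,5S,6S)-2,5,6-trimethyl-6-[(trimethylsilyl)ethynyl]octa-2,7-dien-4-ol | C=C[C@](C)(C#C[Si](C)(C)C)[C@H](C)[C@@H](O)C=C(C)C | intermediate
12 | (4S,5S,6S)-4-[(tert-butyldimethylsilyl)oxy]-2,5,6-trimethyl-6-[(trimethylsilyl)ethynyl]octa-2,7-diene | C=C[C@](C)(C#C[Si](C)(C)C)[C@H](C)[C@@H](O[Si](C)(C)C(C)(C)C)C=C(C)C | intermediate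
13 | B-alkyl-9-borabicyclo[3.3.1]nonane from 12 (boron on the terminal carbon of the former vinyl group) | B1(CC[C@](C)(C#C[Si](C)(C)C)[C@H](C)[C@@H](O[Si](C)(C)C(C)(C)C)C=C(C)C)C2CCCC1CCC2 | intermediate
14 | (3S,4S,5S)-5-[(tert-butyldimethylsilyl)oxy]-3,4,7-trimethyl-3-[(trimethylsilyl)ethynyl]oct-6-en-1-ol | OCC[C@](C)(C#C[Si](C)(C)C)[C@H](C)[C@@H](O[Si](C)(C)C(C)(C)C)C=C(C)C | intermediate
15 | (3S,4S,5S)-5-[(tert-butyldimethylsilyl)oxy]-3-ethynyl-3,4,7-trimethyloct-6-en-1-ol | OCC[C@](C)(C#C)[C@H](C)[C@@H](O[Si](C)(C)C(C)(C)C)C=C(C)C | intermediate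
16 | (3S,4S,5S)-5-[(tert-butyldimethylsilyl)oxy]-3-ethynyl-3,4,7-trimethyloct-6-enal | O=CC[C@](C)(C#C)[C@H](C)[C@@H](O[Si](C)(C)C(C)(C)C)C=C(C)C | intermediate
17 | allyl methoxymethyl ether (3-(methoxymethoxy)prop-1-ene) | C=CCOCOC | starting material
18 | [(2Z)-3-(methoxymethoxy)prop-2-en-1-yl]diisopinocampheylborane (isopinocampheyl groups of the (+)-Ipc2BOMe series) | COCO/C=C\CB([C@H]1C[C@H]2C[C@@H]([C@@H]1C)C2(C)C)[C@H]1C[C@H]2C[C@@H]([C@@H]1C)C2(C)C | intermediate
19 | (3S,4S,6S,7S,8S)-8-[(tert-butyldimethylsilyl)oxy]-6-ethynyl-3-(methoxymethoxy)-6,7,10-trimethylundeca-1,9-dien-4-ol (key-step precursor) | C=C[C@H](OCOC)[C@@H](O)C[C@](C)(C#C)[C@H](C)[C@@H](O[Si](C)(C)C(C)(C)C)C=C(C)C | intermediate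
20 | (3S,4S,5S,7S,8S)-3α-[(tert-butyldimethylsilyl)oxy]-8β-(methoxymethoxy)-11,12,13-trinoreremophila-1,9-dien-7α-ol (key-step product) | COCO[C@@H]1[C@@H](O)C[C@]2(C)C(=C1)C=C[C@H](O[Si](C)(C)C(C)(C)C)[C@H]2C | intermediate
21 | (3S,4S,5S,8S)-3α-[(tert-butyldimethylsilyl)oxy]-8β-(methoxymethoxy)-11,12,13-trinoreremophila-1,9-dien-7-one | COCO[C@@H]1C(=O)C[C@]2(C)C(=C1)C=C[C@H](O[Si](C)(C)C(C)(C)C)[C@H]2C | intermediate
22 | 2-bromoprop-2-en-1-ol | C=C(Br)CO | starting material
23 | lithium 2-lithioprop-2-en-1-olate | C=C([Li])CO[Li] | intermediate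
24 | (3S,4S,5S,7S,8S)-3α-[(tert-butyldimethylsilyl)oxy]-8β-(methoxymethoxy)eremophila-1,9,11(13)-triene-7β,12-diol | COCO[C@@H]1[C@@](O)(C(=C)CO)C[C@]2(C)C(=C1)C=C[C@H](O[Si](C)(C)C(C)(C)C)[C@H]2C | intermediate
25 | (3S,4S,5S,7S,8S)-12-acetoxy-3α-[(tert-butyldimethylsilyl)oxy]-8β-(methoxymethoxy)eremophila-1,9,11(13)-trien-7β-ol | COCO[C@@H]1[C@@](O)(C(=C)COC(C)=O)C[C@]2(C)C(=C1)C=C[C@H](O[Si](C)(C)C(C)(C)C)[C@H]2C | intermediate
26 | (3S,4S,5S,7S,8S)-12-acetoxy-3α-[(tert-butyldimethylsilyl)oxy]eremophila-1,9,11(13)-triene-7β,8β-diol | O[C@@H]1[C@@](O)(C(=C)COC(C)=O)C[C@]2(C)C(=C1)C=C[C@H](O[Si](C)(C)C(C)(C)C)[C@H]2C | intermediate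
27 | (3S,4S,5S,7S)-12-acetoxy-3α-[(tert-butyldimethylsilyl)oxy]-7β-hydroxyeremophila-1,9,11(13)-trien-8-one | O=C1[C@@](O)(C(=C)COC(C)=O)C[C@]2(C)C(=C1)C=C[C@H](O[Si](C)(C)C(C)(C)C)[C@H]2C | intermediate
28 | (3S,4S,5S,7S)-12-acetoxy-3α,7β-dihydroxyeremophila-1,9,11(13)-trien-8-one | O=C1[C@@](O)(C(=C)COC(C)=O)C[C@]2(C)C(=C1)C=C[C@H](O)[C@H]2C | intermediate
29 | (2R)-2-methylbutanoic acid | CC[C@@H](C)C(=O)O | starting material
30 | (2R)-2-methylbutan-1-ol | CC[C@@H](C)CO | intermediate
31 | 2-(triphenylphosphoranylidene)propanal | CC(C=O)=P(c1ccccc1)(c1ccccc1)c1ccccc1 | starting material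
32 | (2R)-2-methylbutanal | CC[C@@H](C)C=O | intermediate
33 | (2E,4R)-2,4-dimethylhex-2-enal | CC[C@@H](C)/C=C(\C)C=O | intermediate
34 | triethyl phosphonoacetate | CCOC(=O)CP(=O)(OCC)OCC | starting material
35 | ethyl (2E,4E,6R)-4,6-dimethylocta-2,4-dienoate | CCOC(=O)/C=C/C(C)=C/[C@H](C)CC | intermediate
36 | (2E,4E,6R)-4,6-dimethylocta-2,4-dienoic acid | OC(=O)/C=C/C(C)=C/[C@H](C)CC | intermediate
37 | (2E,4E,6R)-4,6-dimethylocta-2,4-dienoic 2,4,6-trichlorobenzoic anhydride | O=C(OC(=O)c1c(Cl)cc(Cl)cc1Cl)/C=C/C(C)=C/[C@H](C)CC | intermediate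
38 | CNP0160850.1, 12-acetoxy-7β-hydroxy-8-oxoeremophila-1,9,11(13)-trien-3α-yl (2E,4E,6R)-4,6-dimethylocta-2,4-dienoate | C=C(COC(C)=O)[C@@]1(O)C[C@]2(C)C(=CC1=O)C=C[C@H](OC(=O)/C=C/C(C)=C/[C@H](C)CC)[C@H]2C | target

Total step count: 22 (17 for the core, 4 for the acid, 1 coupling).
Longest linear sequence: 18 steps (steps 1–17 and 22).

Steps most likely to fail

Step 11. The carbene may enter at the alkyne or the isobutenyl group, or stall after the first ring, so that oligomers or the five/seven ring pair form. The fallback replaces the cascade by two ordinary alkene ring closures. Setting out from 19, ethene (1 atm) and RuCl2(=CHPh)(PCy3)2 (first-generation Grubbs catalyst) in CH2Cl2 should convert the alkyne by ene–yne cross-metathesis into the 2-substituted buta-1,3-diene, tetraene F1. The second-generation catalyst in toluene at 80 °C should then close ring A between the C9 vinyl group and the C10 methylene (loss of ethene) and ring B between the C1 vinyl group and the isobutenyl group (loss of 2-methylpropene), coming back at 20.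

Step 13. Deprotonation at C8 may compete with addition and let the diene migrate into conjugation, or the aggregated dilithio reagent may transfer poorly. The fallback uses a simpler nucleophile and oxygenates later. Setting out from 21, isopropenylmagnesium bromide with CeCl3 in THF at −78 °C should give the 7-isopropenyl carbinol F2. Allylic hydroxylation of its one unoxygenated allylic methyl group with catalytic SeO2 and t-BuOOH in CH2Cl2 should then give diol 24, where the route is rejoined.

Step 3. The rearrangement may be slow, or the face selection poor, on this new enynyl ester. The fallback is a racemic rearrangement followed by separation on a chiral auxiliary. Setting out from 5, LiN(i-Pr)2 and Me3SiCl in THF (−78 °C → rt) should give, by way of the E silyl ketene acetal F3, the racemic like acid F4. Its pivaloyl mixed anhydride acylates lithiated (4S)-4-benzyl-1,3-oxazolidin-2-one to the imide of the (2S,3S) acid F5 and the imide of the (2R,3R) acid F6, which are separated by chromatography. LiBH4 in wet Et2O reduces F5 to alcohol 8, where the route is rejoined.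

Further compounds
F1 | step 11 | (3S,4S,6S,7S,8S)-8-[(tert-butyldimethylsilyl)oxy]-6-(buta-1,3-dien-2-yl)-3-(methoxymethoxy)-6,7,10-trimethylundeca-1,9-dien-4-ol | C=C[C@H](OCOC)[C@@H](O)C[C@](C)(C(=C)C=C)[C@H](C)[C@@H](O[Si](C)(C)C(C)(C)C)C=C(C)C
F2 | step 13 | (3S,4S,5S,7S,8S)-3α-[(tert-butyldimethylsilyl)oxy]-8β-(methoxymethoxy)eremophila-1,9,11(13)-trien-7β-ol | COCO[C@@H]1[C@@](O)(C(C)=C)C[C@]2(C)C(=C1)C=C[C@H](O[Si](C)(C)C(C)(C)C)[C@H]2C
F3 | step 3 | E silyl ketene acetal of 5 (methyl trans to O–Si) | C/C=C(/O[Si](C)(C)C)OC/C=C(\C)C#C[Si](C)(C)C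
F4 | step 3 | racemic (2S*,3S*)-2,3-dimethyl-3-[(trimethylsilyl)ethynyl]pent-4-enoic acid (both enantiomers) | C=C[C@](C)(C#C[Si](C)(C)C)[C@H](C)C(=O)O.C=C[C@@](C)(C#C[Si](C)(C)C)[C@@H](C)C(=O)O
F5 | step 3 | (4S)-4-benzyl-3-{(2S,3S)-2,3-dimethyl-3-[(trimethylsilyl)ethynyl]pent-4-enoyl}-1,3-oxazolidin-2-one | C=C[C@](C)(C#C[Si](C)(C)C)[C@H](C)C(=O)N1[C@@H](Cc2ccccc2)COC1=O
F6 | step 3 | (4S)-4-benzyl-3-{(2R,3R)-2,3-dimethyl-3-[(trimethylsilyl)ethynyl]pent-4-enoyl}-1,3-oxazolidin-2-one | C=C[C@@](C)(C#C[Si](C)(C)C)[C@@H](C)C(=O)N1[C@@H](Cc2ccccc2)COC1=O
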